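The target in these flasks grows at a rate we can read from the samples, so we follow that rate.

| flask | substrate | coupling partner | free catalyst | second catalyst | temperature | remark | time |
|---|---|---|---|---|---|---|---|
| alder | 0.059 M | 0.0649 M | 30 µM | 16 µM | 88 °C | run made earlier |  |
| elm | 0.059 M | 0.0649 M | 30 µM | 66 µM | 104 °C | run made earlier |  |
| ash | 0.059 M | 0.0649 M | 60 µM | 33 µM | 88 °C | run made earlier |  |
| Friday's | 0.059 M | 0.0649 M | 30 µM | 33 µM | 80 °C |  | 25 min |
| Monday's | 0.059 M | 0.0649 M | 30 µM | 33 µM | 95 °C |  | 25 min |
| Thursday's | 0.059 M | 0.0649 M | 30 µM | 33 µM | 110 °C |  | 25 min |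

| run | time / min | target / % | substrate / % |
|---|---|---|---|
| alder | 2.00 | 18 | 0 |
| alder | 5.00 | 35 | 2 |
| alder | 10.0 | 53 | 2 |
| alder | 15.0 | 67 | 0 |
| elm | 0.667 | 36 | 0 |
| elm | 1.50 | 61 | 3 |
| elm | 3.00 | 77 | 2 |
| elm | 5.00 | 86 | 0 |
| ash | 1.33 | 23 | 3 |
| ash | 3.00 | 41 | 0 |
| ash | 6.00 | 64 | 1 |
| ash | 15.0 | 89 | 0 |

(scatter of a reading: 2 percentage points)

- which of the two there is more of at the end, counted by the substrate in each, Friday's (target / side product)
- which of the two there is more of at the end, counted by the substrate in each, Monday's (target / side product)
- which of the two there is more of at the end, counted by the substrate in each, Thursday's (target / side product)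
- amount of target at the end, in percent of the substrate charged, Friday's
- amount of target at the end, in percent of the substrate charged, Monday's
- amount of target at the end, in percent of the substrate charged, Thursday's

- percentages count the substrate that a species holds: one homo dimer or side product counts as two
- the analysis behind the earlier runs scatters by 2 percentage points, standard deviation
- steps that have been proposed: 2 substrate -> homo dimer; substrate + free catalyst -> free catalyst + open intermediate; second catalyst + open intermediate <-> catalyst intermediate; substrate + open intermediate -> side product; coupling partner + catalyst intermediate -> second catalyst + target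

In ash the target starts at 0.173 min⁻¹ of the charge, then runs at 0.108 min⁻¹, then 0.0767 min⁻¹, and over its last interval at 0.0278 min⁻¹. The slowing comes in factors of 1.60, 1.41 and 2.76, which multiply to 6.22.

Alder, with 16 µM of second catalyst against ash's 33 µM, starts at 0.0900 min⁻¹, about half of ash's rate. Its last reading, 67%, comes at 7.27 min once its time is scaled by second catalyst, close to ash's 64% at 6.00 min. Elm reads 61% at 1.50 min, level with that ash reading within the scatter, yet its scaled time is 3.00 min. Ash also carries 60 µM of free catalyst against the 30 µM of alder and elm, and we leave that difference out of the comparison by choice. With it left aside, these scattered readings give a clock factor of 2.00 between 88 °C and 104 °C.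

We therefore reckon each flask in ash time (a normalised time): elapsed minutes, times second catalyst over ash's, times that factor taken in proportion to the temperature difference. For Friday's the temperature factor is 0.707, so we reckon its start at 0.122 min⁻¹, and

ash time, Friday's = 17.7 min

ash time, Monday's = 33.9 min

ash time, Thursday's = 64.8 min

Friday's ends just past ash's last reading, so we commit to about 89%, with 96.4% as the sum if ash's last rate held. Monday's and Thursday's lie far beyond that reading, and we take both as finished near the same height. Ash's last reading leaves 11.0% for everything else, so we put target ahead of side product in Friday's, Monday's and Thursday's.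

The forecast gives 83%, 86% and 84%, its Friday figure lower than ours, with “Target dominates throughout”.

The flasks give target 88.5%, 90.1% and 87.5%, against side product 2.08%, 2.72% and 3.42%.

    2 substrate → homo dimer (k = 0.0980 M⁻¹ s⁻¹, Ea = 73.0 kJ mol⁻¹)
    substrate + free catalyst → free catalyst + open intermediate (k = 3900 M⁻¹ s⁻¹, Ea = 45.0 kJ mol⁻¹)
    second catalyst + open intermediate ⇌ catalyst intermediate (K = 44.0 M⁻¹, k = 1700 M⁻¹ s⁻¹, Ea = 50.0 kJ mol⁻¹, ΔH = −3.00 kJ mol⁻¹)
    substrate + open intermediate → side product (k = 0.0480 M⁻¹ s⁻¹, Ea = 68.0 kJ mol⁻¹)
    coupling partner + catalyst intermediate → second catalyst + target (k = 99.0 M⁻¹ s⁻¹, Ea = 42.0 kJ mol⁻¹)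
    (constants at 80 °C)

Friday's ended at 17.7 min of ash time with 88.5%, beside ash's 89%. Its neighbouring flask is the same with 2.0 × 10⁻⁵ M of second catalyst, so the neighbour's 25 min come to 10.7 min of ash time, a point Friday's own flask passes at 15.2 min. Friday's held 75.8% at 12.5 min and 88.5% at 25.0 min, so the reckoning places the neighbour between them, and the neighbour ends with 80.4% of target.

The runs are simulated from invented constants; scatter was added.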